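Start at the early times. In the first 10.0 s the summer run loses 6.5 percentage points of left-handed substrate and the dusk run 6.6 points, though dusk holds more added ligand. The spring run, with twice the free catalyst and twice the added ligand of summer, loses 12 points. Next rung: by 120 s the ligand shows, with dusk at 9.6 % of left-handed substrate, above summer at 8.6 %. Last rung: right-handed substrate averages 50.0 % over the spring run, while left-handed substrate reads 0.4 % at 120 s.

| flask | left-handed substrate | right-handed substrate | reagent | free catalyst | added ligand | remark | time |
|---|---|---|---|---|---|---|---|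
| summer | 0.50 M | 0.50 M | 1.5 equiv | 0.5 mol% | 0.65 mM | run made earlier |  |
| dusk | 0.50 M | 0.50 M | 1.5 equiv | 0.5 mol% | 0.98 mM | run made earlier |  |
| spring | 0.50 M | 0.50 M | 1.5 equiv | 1 mol% | 1.3 mM | run made earlier |  |
| flask | 0.50 M | 0.50 M | 1.50 equiv | 0.5 mol% | 1.3 mM |  | 2.0 min |

- summer (time / s: left-handed substrate / %, right-handed substrate / %): 10.0: 43.5, 50.2; 20.0: 38.4, 50.3; 30.0: 34.2, 49.5; 50.0: 25.5, 49.4; 80.0: 17.6, 50.4; 90.0: 14.7, 49.7; 120: 8.6, 50.3
- dusk (time / s: left-handed substrate / %, right-handed substrate / %): 10.0: 43.4, 50.1; 20.0: 39.0, 50.2; 30.0: 34.5, 50.0; 50.0: 26.9, 50.0; 80.0: 18.1, 50.2; 90.0: 15.5, 50.5; 120: 9.6, 49.7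
- spring (time / s: left-handed substrate / %, right-handed substrate / %): 10.0: 37.5, 50.2; 30.0: 22.3, 50.1; 60.0: 8.3, 49.8; 80.0: 3.6, 50.2; 120: 0.4, 49.6

(each reading ± 0.3 percentage points)

- free catalyst is single-handed; left-handed substrate and right-handed substrate are mirror images of each other, charged as a racemate, each of them at the stated concentration
- the numbers in the tables scatter by 0.3 percentage points (one standard deviation)
- an excess is the difference of the two amounts in percent of their sum
- an excess is below zero if the other one leads

- part of the left-handed substrate and right-handed substrate charged together that has reacted at 2.0 min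
- excess of left-handed product over right-handed product in the product at 2.0 min
- excess of right-handed substrate over left-handed substrate among what is left of the two at 2.0 min

Scale this kinetic resolution from the symmetric case. The spring run reads 0.999 for the sorting number: the gap between the two substrates divided by what has reacted, zero for a catalyst blind to handedness, one for perfect sorting. Multiply it by c/(1−c) to get eS; where lost substrate has become product, it equals the product excess.

For the flask, draw a straight line through summer and dusk at 120 s and extend it to 1.3 mM of ligand. That line reads 10.6 % of left-handed substrate, so I reckon c at 39.4 % and eS at 65.0 %.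

The forecast gives c 38.8 % (36.5 % to 41 %), eP 100 % (98.5 % to 100 %) and eS 63.4 % (59 % to 68 %), reasoning that “the ligand titrates catalyst one-to-one”. My c stands 0.60 points above its value.

The flask gives c 38.9 %, eP 99.9 % and eS 63.5 %.

    reagent ⇌ dormant form (K = 0.750, k = 0.493 s⁻¹)
    reagent + catalyst intermediate B → free catalyst + right-handed product (k = 0.0835 M⁻¹ s⁻¹)
    free catalyst + added ligand ⇌ idle complex (K = 23700 M⁻¹, k = 72.2 M⁻¹ s⁻¹)
    free catalyst + right-handed substrate ⇌ catalyst intermediate B (K = 0.920 M⁻¹, k = 1770 M⁻¹ s⁻¹)
    2 free catalyst → spent catalyst (k = 8.26 M⁻¹ s⁻¹)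
    free catalyst + left-handed substrate ⇌ catalyst intermediate A (K = 61.0 M⁻¹, k = 228 M⁻¹ s⁻¹)
    reagent + catalyst intermediate A → free catalyst + left-handed product (k = 6.24 M⁻¹ s⁻¹)

The forecast holds, each value inside its range. Put the flask's c through the sorting number: 63.6 % for eS, against 63.5 %. The neighbouring flask keeps the other charges and the time but has 0.380 equiv of reagent, and its c falls to 11.2 %, below the low end of the forecast's range for this flask, 36.5 %. Its eP stays at 99.9 %. The same sorting number on that c gives eS 12.6 %; the neighbouring flask gives 12.6 %.

The data are calculated for an exercise; noise was put on by code.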